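(The rate constants come from no measurement; no experiment stands behind them.)

A small charge of Q, 0.050 M in cedar, meets 2.50 equiv of X while L feeds base Z into the solution, and the meeting took up how much E stands at the end of cedar and of the larger flasks.

    Q + X → G + E (k1 = 36 M⁻¹ min⁻¹)
    G + Z ⇌ G.Z (K2 = 1.6 × 10⁷ M⁻¹, k2 = 31 M⁻¹ min⁻¹)
    X + G ⇌ X.G, settled at all times (K3 = 180 M⁻¹)
    L ⇌ Z, rate k4*(csat - [Z]) (k4 = 3.4 min⁻¹, csat = 2.5 mM)

| flask | Q | X | L | time |
|---|---|---|---|---|
| cedar | 0.050 M | 2.50 equiv | 2.5 mM (held) | 6.0 min |
| maple | 0.10 M | 2.50 equiv | 2.5 mM (held) | 6.0 min |
| elm | 0.20 M | 2.50 equiv | 2.5 mM (held) | 6.0 min |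
| larch | 0.40 M | 2.50 equiv | 2.5 mM (held) | 6.0 min |

1. [E] at the end for cedar, maple, elm, larch, in this order
2. how that number moves from the first to the last of them (falls all the way / rises all the way / falls, then rises / hardly changes / rises, then falls)

- at the start none of Z is dissolved
- "hardly changes" means that all values lie within two and a half points (for a concentration: within two and a half percent of the largest)
- run time (cedar): 6.0 min

Minutes. I opened by saying that the concentration to watch was free [X]: the step Q + X is first order in each, so the fraction of Q lost per minute at any moment equals 36 M⁻¹ min⁻¹ times free [X], and that value falls as X is used and bound.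

I then put the hard case. Each Q that reacts uses one X and gives one G, and each G can hold one more X as X.G, which is likely since the constant of that binding times [X] at the start of cedar is 22, well above one. So free [X] in cedar stays at or above 0.0250 M.

I proposed carrying the floor rate, 0.900 min⁻¹ in cedar: the rate constant of the Q + X step times the free [X] left if every G holds one X. Over 6.0 min that makes 5.40 lifetimes, each cutting Q by a factor of e, so at most 0.452 % of cedar's Q remains. The floor grows with the charge, to 7.20 min⁻¹ in larch, so I committed to [E] following the charge of Q.

The forecast was then read: 0.05 M, 0.1 M, 0.2 M and 0.4 M, so rises all the way, on the ground that “about 0.5 equiv stays free”. We shared that ground, but we differed on the lowest rate: the forecast gave at least about 1.4 per minute, and I held to 0.900 min⁻¹ in cedar.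

The simulation gives 0.0500 M, 0.100 M, 0.200 M and 0.400 M, so rises all the way. Cedar holds 0.0214 % of its Q after 6.00 min, less than the limit from the floor. Its 27 % of X still unbound gives a loss rate of 1.23 min⁻¹, above the floor. In elm the floor is 3.60 min⁻¹, and the 23 % of X unbound after 6.00 min gives 4.07 min⁻¹, above it.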